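**Retrosynthetic overview**

1. The oxane ring is opened at the bond between the ring oxygen O1 and the quaternary carbon C2 (the carbon bearing methyl and the cyclohexyl group). This leads to an acyclic (3S,5S)-bromo diol. In the forward direction the oxane is formed last, by Markovnikov alkoxymercuration–demercuration.
2. Enabling feature: in that diol the future C2 is the inner carbon of an exocyclic C=CH2 group attached to the cyclohexane ring, and the tertiary hydroxyl oxygen on the CMe2 carbon sits so that O and this carbon close a six-membered ring in the 6-exo mode. The =CH2 carbon becomes the C2 methyl group.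
3. The bromo diol comes from SN2 opening of an (R)-epoxide by bromide. The epoxide comes from Shi epoxidation of a prenyl-type alkene, which comes from cross-metathesis after Brown allylation of a 2-substituted acrolein.
4. The acrolein comes from SeO2 oxidation of a 1-bromo-2-chloro-limonene, made by methylenation of a methyl ketone. The ring Br/Cl pair is set at the ketone stage (bromohydrin, trans epoxide, diaxial chlorohydrin, HBr); the acetyl group is an acid-proof stand-in for isopropenyl.
5. Ring order: the cyclohexane ring is taken intact from (R)-limonene and its CH stereocentre is kept throughout; the oxane ring is formed last.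

Key step: step 11

Remark: (−)-Ipc2B(allyl) and Li2NiBr4 are assumed to be used as pre-formed stock solutions; oxane locants (O1, C2 quaternary, C3 carbinol, C5 CHBr, C6 CMe2) are used for the side-chain atoms throughout.

**Step 1**
Reactants: 1 (R)-(+)-limonene
Product: 2 1-[(1R)-4-methylcyclohex-3-en-1-yl]ethan-1-one
Conditions: K2OsO4·2H2O (2 mol %), NaIO4 (4 equiv), 2,6-lutidine, 1,4-dioxane/H2O 3:1, 0 °C to rt
Reagents that add atoms: sodium periodate, [Na+].[O-]I(=O)(=O)=O
Why: Lemieux–Johnson oxidative cleavage, in which osmium tetroxide should dihydroxylate the unhindered exocyclic 1,1-disubstituted alkene in preference to the endocyclic trisubstituted one and periodate cleaves the diol, leaving the ring stereocentre untouched.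

**Step 2**
Reactants: 2 1-[(1R)-4-methylcyclohex-3-en-1-yl]ethan-1-one
Product: 4 1-[(1R,3R,4S)-3,4-epoxy-4-methylcyclohexyl]ethan-1-one (trans epoxide, oxygen cis to acetyl), via diaxial bromohydrin 3 (not isolated)
Conditions: N-bromosuccinimide (1.05 equiv), acetone/H2O 4:1, 0 °C; then 2 M aq NaOH, 0 °C to rt
Reagents that add atoms: water, O
Why: Bromohydrin formation followed by Williamson-type epoxide closure, in which the reversibly formed bromonium ion is opened by water only where Markovnikov and trans-diaxial (Fürst–Plattner) attack coincide, so that the tertiary OH is cis and the secondary Br trans to the acetyl group, and hydroxide then closes the epoxide with inversion at the CH–Br carbon.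

**Step 3**
Reactants: 4 1-[(1R,3R,4S)-3,4-epoxy-4-methylcyclohexyl]ethan-1-one
Product: 5 1-[(1R,3S,4S)-3-chloro-4-hydroxy-4-methylcyclohexyl]ethan-1-one
Conditions: LiCl (3 equiv), AcOH (3 equiv), THF, rt
Reagents that add atoms: lithium chloride, [Li+].[Cl-]
Why: Acid-assisted SN2 opening of the epoxide by chloride (halohydrin formation), in which only attack at the secondary epoxide carbon is trans-diaxial, so chloride should enter there with inversion and leave the axial tertiary alcohol.

**Step 4**
Reactants: 5 1-[(1R,3S,4S)-3-chloro-4-hydroxy-4-methylcyclohexyl]ethan-1-one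
Product: 6 1-[(1R,3S,4S)-4-bromo-3-chloro-4-methylcyclohexyl]ethan-1-one
Conditions: HBr (33 wt % in AcOH, 5 equiv), CH2Cl2, 0 °C to rt
Reagents that add atoms: hydrogen bromide, Br
Why: SN1-type substitution of the tertiary alcohol with retention, in which ionisation is assisted by the antiperiplanar axial C–Cl bond and bromide re-enters axially anti to chlorine, while any alkene formed by E1 loss re-adds HBr in the Markovnikov sense through the same cation, so the trans-diaxial bromochloride (equatorial methyl, also the more stable isomer) should result.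

**Step 5**
Reactants: 6 1-[(1R,3S,4S)-4-bromo-3-chloro-4-methylcyclohexyl]ethan-1-one
Product: 7 (1S,2S,4R)-1-bromo-2-chloro-1-methyl-4-(prop-1-en-2-yl)cyclohexane
Conditions: Cp2TiMe2 (2 equiv), toluene, 65 °C, dark
Reagents that add atoms: dimethyltitanocene, C[Ti](C)(C1C=CC=C1)C1C=CC=C1
Why: Petasis methylenation, in which thermally generated Cp2Ti=CH2 adds to the ketone by [2+2] cycloaddition and cycloreverts to the 1,1-disubstituted alkene under non-basic conditions, so neither E2 loss of HBr nor epimerisation of the α-carbon is expected.

**Step 6**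
Reactants: 7 (1S,2S,4R)-1-bromo-2-chloro-1-methyl-4-(prop-1-en-2-yl)cyclohexane
Product: 8 2-[(1R,3S,4S)-4-bromo-3-chloro-4-methylcyclohexyl]prop-2-enal
Conditions: SeO2 (1.5 equiv), 1,4-dioxane, 70 °C
Reagents that add atoms: selenium dioxide, O=[Se]=O
Why: Selenium dioxide allylic oxidation (ene reaction, then [2,3]-sigmatropic shift) taken to the aldehyde level, in which the methyl group is preferred over the only other allylic position, the ring methine, and no stereocentre is touched.

**Step 7**
Reactants: 8 2-[(1R,3S,4S)-4-bromo-3-chloro-4-methylcyclohexyl]prop-2-enal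
Product: 10 (3S)-2-[(1R,3S,4S)-4-bromo-3-chloro-4-methylcyclohexyl]hexa-1,5-dien-3-ol, via borinate ester 9 (not isolated)
Conditions: (−)-Ipc2B(allyl) (1.0 M in pentane, 1.3 equiv), Et2O, −100 to −78 °C; then HOCH2CH2NH2, rt
Reagents that add atoms: (−)-B-allyldiisopinocampheylborane (from (+)-α-pinene), C=CCB([C@@H]1C[C@@H]2C[C@H]([C@H]1C)C2(C)C)[C@@H]1C[C@@H]2C[C@H]([C@H]1C)C2(C)C
Why: Brown asymmetric allylboration through a closed chair (Zimmerman–Traxler) transition state, in which the reagent derived from (+)-α-pinene should deliver the allyl group to the Si face of the aldehyde and so set the carbinol centre as (S) under reagent control, ethanolamine then releasing the alcohol from the borinate.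

**Step 8**
Reactants: 10 (3S)-2-[(1R,3S,4S)-4-bromo-3-chloro-4-methylcyclohexyl]hexa-1,5-dien-3-ol
Product: 11 (3S)-2-[(1R,3S,4S)-4-bromo-3-chloro-4-methylcyclohexyl]-6-methylhepta-1,5-dien-3-ol
Conditions: 2-methylbut-2-ene (large excess), second-generation Grubbs catalyst RuCl2(=CHPh)(PCy3)(H2IMes) (5 mol %), CH2Cl2, 40 °C
Reagents that add atoms: 2-methylbut-2-ene, CC=C(C)C
Why: Olefin cross-metathesis with 2-methylbut-2-ene as an isobutene equivalent should convert the monosubstituted alkene into the trisubstituted prenyl-type alkene, while the hindered 1,1-disubstituted alkene is not a competent partner and no stereocentre is touched.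

**Step 9**
Reactants: 11 (3S)-2-[(1R,3S,4S)-4-bromo-3-chloro-4-methylcyclohexyl]-6-methylhepta-1,5-dien-3-ol
Product: 12 (2S)-3-[(1R,3S,4S)-4-bromo-3-chloro-4-methylcyclohexyl]-1-[(2R)-3,3-dimethyloxiran-2-yl]but-3-en-2-ol
Conditions: D-fructose-derived Shi ketone (0.3 equiv), Oxone (2KHSO5·KHSO4·K2SO4, 1.5 equiv), K2CO3, Bu4NHSO4, MeCN/CH2(OMe)2/aq Na2B4O7 buffer (pH 10.5), 0 °C
Reagents that add atoms: potassium peroxymonosulfate, [K+].[O-]S(=O)(=O)OO
Why: Shi asymmetric epoxidation, in which the chiral dioxirane attacks the electron-rich trisubstituted alkene through a spiro transition state and the D-fructose-derived catalyst should set the CH epoxide carbon as (R), while the 1,1-disubstituted allylic-alcohol alkene, a poor substrate for this catalyst, is left.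

**Step 10**
Reactants: 12 (2S)-3-[(1R,3S,4S)-4-bromo-3-chloro-4-methylcyclohexyl]-1-[(2R)-3,3-dimethyloxiran-2-yl]but-3-en-2-ol
Product: 13 (3S,5S)-5-bromo-2-[(1R,3S,4S)-4-bromo-3-chloro-4-methylcyclohexyl]-6-methylhept-1-ene-3,6-diol
Conditions: Li2NiBr4 (0.4 M in THF, 2 equiv), THF, 0 °C to rt; pH 7 phosphate buffer work-up
Reagents that add atoms: dilithium tetrabromonickelate, [Li+].[Li+].[Ni+2].[Br-].[Br-].[Br-].[Br-]
Why: Epoxide opening by soft bromide (halohydrin formation) in an SN2 process at the less substituted epoxide carbon, so the C–Br centre should form with inversion, (R)-epoxide to (S)-bromide, and the tertiary alcohol needed as the nucleophile of step 11 is released.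

**Step 11**
Reactants: 13 (3S,5S)-5-bromo-2-[(1R,3S,4S)-4-bromo-3-chloro-4-methylcyclohexyl]-6-methylhept-1-ene-3,6-diol
Product: 15 (2S,3S,5S)-5-bromo-2-[(1R,3S,4S)-4-bromo-3-chloro-4-methylcyclohexyl]-2,6,6-trimethyloxan-3-ol, via alkylmercury acetate 14 (not isolated)
Conditions: Hg(OAc)2 (1.05 equiv), CH2Cl2, −20 to 0 °C; then NaBH4, 3 M aq NaOH, 0 °C
Reagents that add atoms: none
Why: Intramolecular alkoxymercuration–demercuration (Markovnikov hydroalkoxylation): Hg(OAc)2 forms a mercurinium ion on the 1,1-disubstituted alkene and the tertiary hydroxyl attacks the more substituted alkene carbon, so the oxane closes by 6-exo-trig O–C2 bond formation (the alternative 7-endo attack at the CH2 terminus is anti-Markovnikov), and NaBH4 then replaces mercury by hydrogen, turning the former =CH2 into the C2 methyl group. The closest known reaction type is the mercury-mediated cyclisation of tertiary alkenols to 2,2,6,6-tetrasubstituted oxanes and related di-tertiary terpene ethers. The new quaternary centre C2 is controlled by the existing centres C3 and C5 through a chair transition state: with C3–OH and C5–Br anti, one chair has Br equatorial, the allylic C–O bond in the alkene plane (the non-deactivating arrangement for electrophilic addition to allylic alcohols, OH then axial) and the cyclohexyl group equatorial, away from the axial methyl of the CMe2 carbon, which places the mercuriomethyl group axial and should give (2S). The competing chair (Br axial, C–O bond perpendicular to the alkene plane) leads to the C2 epimer and should be disfavoured; the expected product is also judged the more stable isomer (axial OH able to hydrogen-bond to the ring oxygen, equatorial Br and cyclohexyl), so partial reversibility of the mercuration should work in the same direction. Chemoselectivity should hold because only one alkene is present, the secondary OH cannot reach the mercurinium carbon in a ring of reasonable size, and a near-stoichiometric charge of divalent mercury at low temperature limits halide abstraction from the C–Br bonds.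

**Compound list**

1 | (R)-(+)-limonene | CC(=C)[C@@H]1CCC(C)=CC1 | starting material
2 | 1-[(1R)-4-methylcyclohex-3-en-1-yl]ethan-1-one | CC(=O)[C@@H]1CCC(C)=CC1 | intermediate
3 | 1-[(1R,3S,4S)-3-bromo-4-hydroxy-4-methylcyclohexyl]ethan-1-one | CC(=O)[C@@H]1CC[C@](C)(O)[C@@H](Br)C1 | intermediate
4 | 1-[(1R,3R,4S)-3,4-epoxy-4-methylcyclohexyl]ethan-1-one | CC(=O)[C@@H]1CC[C@]2(C)O[C@@H]2C1 | intermediate
5 | 1-[(1R,3S,4S)-3-chloro-4-hydroxy-4-methylcyclohexyl]ethan-1-one | CC(=O)[C@@H]1CC[C@](C)(O)[C@@H](Cl)C1 | intermediate
6 | 1-[(1R,3S,4S)-4-bromo-3-chloro-4-methylcyclohexyl]ethan-1-one | CC(=O)[C@@H]1CC[C@](C)(Br)[C@@H](Cl)C1 | intermediate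
7 | (1S,2S,4R)-1-bromo-2-chloro-1-methyl-4-(prop-1-en-2-yl)cyclohexane | CC(=C)[C@@H]1CC[C@](C)(Br)[C@@H](Cl)C1 | intermediate
8 | 2-[(1R,3S,4S)-4-bromo-3-chloro-4-methylcyclohexyl]prop-2-enal | O=CC(=C)[C@@H]1CC[C@](C)(Br)[C@@H](Cl)C1 | intermediate
9 | (3S)-2-[(1R,3S,4S)-4-bromo-3-chloro-4-methylcyclohexyl]hexa-1,5-dien-3-yl diisopinocampheylborinate | C=CC[C@H](OB([C@@H]1C[C@@H]2C[C@H]([C@H]1C)C2(C)C)[C@@H]1C[C@@H]2C[C@H]([C@H]1C)C2(C)C)C(=C)[C@@H]1CC[C@](C)(Br)[C@@H](Cl)C1 | intermediate
10 | (3S)-2-[(1R,3S,4S)-4-bromo-3-chloro-4-methylcyclohexyl]hexa-1,5-dien-3-ol | C=CC[C@H](O)C(=C)[C@@H]1CC[C@](C)(Br)[C@@H](Cl)C1 | intermediate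
11 | (3S)-2-[(1R,3S,4S)-4-bromo-3-chloro-4-methylcyclohexyl]-6-methylhepta-1,5-dien-3-ol | CC(C)=CC[C@H](O)C(=C)[C@@H]1CC[C@](C)(Br)[C@@H](Cl)C1 | intermediate
12 | (2S)-3-[(1R,3S,4S)-4-bromo-3-chloro-4-methylcyclohexyl]-1-[(2R)-3,3-dimethyloxiran-2-yl]but-3-en-2-ol | CC1(C)O[C@@H]1C[C@H](O)C(=C)[C@@H]2CC[C@](C)(Br)[C@@H](Cl)C2 | intermediate
13 | (3S,5S)-5-bromo-2-[(1R,3S,4S)-4-bromo-3-chloro-4-methylcyclohexyl]-6-methylhept-1-ene-3,6-diol | CC(C)(O)[C@@H](Br)C[C@H](O)C(=C)[C@@H]1CC[C@](C)(Br)[C@@H](Cl)C1 | intermediate
14 | [(2S,3S,5S)-5-bromo-2-[(1R,3S,4S)-4-bromo-3-chloro-4-methylcyclohexyl]-3-hydroxy-6,6-dimethyloxan-2-yl]methylmercury acetate | CC1(C)O[C@@](C[Hg]OC(C)=O)([C@@H]2CC[C@](C)(Br)[C@@H](Cl)C2)[C@@H](O)C[C@@H]1Br | intermediate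
15 | (2S,3S,5S)-5-bromo-2-[(1R,3S,4S)-4-bromo-3-chloro-4-methylcyclohexyl]-2,6,6-trimethyloxan-3-ol | CC1(C)O[C@@](C)([C@@H]2CC[C@](C)(Br)[C@@H](Cl)C2)[C@@H](O)C[C@@H]1Br | target

**Totals and risks**

Total step count: 11. Longest linear sequence: 11 steps (fully linear from (R)-limonene).

Steps most likely to fail:

Step 11 (key step). Attack on the wrong face of the alkene would give the C2 epimer; divalent mercury could assist loss of bromide from a halogenated carbon; and the β-alkoxy organomercurial could revert to the alkene during borohydride reduction. The fallback sets out from 13 and comes back at 15. It is a cobalt-catalysed hydrogen-atom-transfer hydroalkoxylation (radical–polar crossover): Co(salen) (divalent cobalt, N,N′-bis(salicylidene)ethylenediamine complex, catalytic), N-fluoro-2,4,6-trimethylpyridinium tetrafluoroborate and PhSiH3 in CH2Cl2 at 0 °C. A hydrogen atom is delivered to the =CH2 carbon, the tertiary radical is oxidised, and the tertiary hydroxyl captures it in the same 6-exo sense, without mercury and without a reduction step. This fallback makes no new compound (entry F0).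

Step 10. Bromide could attack the tertiary epoxide carbon, or the free secondary hydroxyl could open the epoxide first. The fallback sets out from 11 (bypassing 12) and comes back at 13. It is an electrophilic bromohydroxylation with N-bromosuccinimide in THF/H2O at 0 °C. Markovnikov opening of the bromonium ion by water fixes bromine on the CH carbon and the hydroxyl on the CMe2 carbon whatever the face of attack, and the less nucleophilic 1,1-disubstituted allylic-alcohol alkene should not compete. There is no facial control, so 13 should form together with its C5 epimer (3S,5R)-5-bromo-2-[(1R,3S,4S)-4-bromo-3-chloro-4-methylcyclohexyl]-6-methylhept-1-ene-3,6-diol F1, from which it is separated by chromatography.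

Step 4. Ionisation of the chlorine-deactivated tertiary alcohol could be too slow, could lead to elimination without re-addition of HBr, or could proceed through an open cation that loses the trans-diaxial arrangement. The fallback sets out from 2 and comes back at 6, and reverses the order in which the halogens are introduced. Epoxidation of 2 with m-chloroperbenzoic acid in CH2Cl2 at 0 °C should give, besides 4, the cis epoxide 1-[(1R,3S,4R)-3,4-epoxy-4-methylcyclohexyl]ethan-1-one F2, which is separated. In F2 Markovnikov and trans-diaxial opening coincide at the tertiary carbon, so aqueous HBr in Et2O at −20 °C should give the diaxial bromo alcohol 1-[(1R,3S,4S)-4-bromo-3-hydroxy-4-methylcyclohexyl]ethan-1-one F3. SOCl2 in Et2O then replaces the axial hydroxyl by chloride with retention through neighbouring-group participation of the antiperiplanar bromine, giving 6.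

**Further compounds**

F0 | step 11 | none | none
F1 | step 10 | (3S,5R)-5-bromo-2-[(1R,3S,4S)-4-bromo-3-chloro-4-methylcyclohexyl]-6-methylhept-1-ene-3,6-diol | CC(C)(O)[C@H](Br)C[C@H](O)C(=C)[C@@H]1CC[C@](C)(Br)[C@@H](Cl)C1
F2 | step 4 | 1-[(1R,3S,4R)-3,4-epoxy-4-methylcyclohexyl]ethan-1-one | CC(=O)[C@@H]1CC[C@@]2(C)O[C@H]2C1
F3 | step 4 | 1-[(1R,3S,4S)-4-bromo-3-hydroxy-4-methylcyclohexyl]ethan-1-one | CC(=O)[C@@H]1CC[C@](C)(Br)[C@@H](O)C1
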